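**Retrosynthetic overview**
- Disconnect the aryl ketone bond, ArA–C(=O), by a photo-Fries rearrangement of the 3-hydroxy-2-prenylphenyl ester of the (R)-α-hydroxy acid. The 2-prenylresorcinol ring is symmetric with C2 blocked, so ortho and para acyl migration give the same ketone.
- Disconnect the ester C–O bond to 2-prenylresorcinol and (R)-2-hydroxy-3-(4-hydroxy-3-prenylphenyl)propanoic acid.
- The B-ring prenyl comes from a Stille coupling on an aryl iodide; the (R)-carbinol comes from D-tyrosine by iodination and retentive diazotisation.
- The A-ring prenyl comes from directed ortho-lithiation of resorcinol bis-MOM ether.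
- No rings are formed; both benzene rings are purchased.

Assumption: the stereocentre in the SMILES is (R) by CIP analysis, and 1,3-bis(methoxymethoxy)benzene and tributyl(prenyl)stannane are taken as catalogue items.

**Step 1**
Reactants: 1, 1,3-bis(methoxymethoxy)benzene; 2, prenyl bromide (1-bromo-3-methylbut-2-ene)
Product: 3, 1,3-bis(methoxymethoxy)-2-(3-methylbut-2-enyl)benzene
Conditions: n-BuLi, THF, 0 °C to rt; then 2, −78 °C to rt
Reagents that add atoms: prenyl bromide (2), CC(C)=CCBr
Why: Directed ortho-metalation, in which the two OMOM groups direct lithiation to C2 and the aryllithium is alkylated by the allylic bromide (SN2).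

**Step 2**
Reactants: 3
Product: 4, 2-(3-methylbut-2-enyl)benzene-1,3-diol (2-prenylresorcinol)
Conditions: 3 M aq HCl, MeOH, 50 °C, about 1 h
Reagents that add atoms: none
Why: Acid-catalysed MOM acetal methanolysis, kept mild and short so the prenyl group does not cyclise onto the phenol to give the chroman.

**Step 3**
Reactants: 5, D-tyrosine ((R)-2-amino-3-(4-hydroxyphenyl)propanoic acid)
Product: 6, 3-iodo-D-tyrosine ((R)-2-amino-3-(4-hydroxy-3-iodophenyl)propanoic acid)
Conditions: I2 (1.0 equiv), KI, conc. aq NH3, 0 °C; then AcOH to pH 5
Reagents that add atoms: iodine, II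
Why: Electrophilic aromatic iodination of the phenoxide ortho to OH (para is blocked), with one equivalent giving the mono-iodide, which precipitates at its isoelectric point; the stereocentre is untouched.

**Step 4**
Reactants: 6
Product: 7, (R)-2-hydroxy-3-(4-hydroxy-3-iodophenyl)propanoic acid
Conditions: NaNO2 (3 equiv), 0.5 M H2SO4, H2O–dioxane, 0 °C to rt
Reagents that add atoms: water, O
Why: Diazotisation of the α-amino acid with hydrolysis, where carboxylate participation (α-lactone) and opening by water is a double inversion, so net retention carries (R) from the amine to the alcohol.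

**Step 5**
Reactants: 7; 8, tributyl(3-methylbut-2-enyl)stannane
Product: 9, (R)-2-hydroxy-3-[4-hydroxy-3-(3-methylbut-2-enyl)phenyl]propanoic acid
Conditions: 8 (1.5 equiv), Pd(PPh3)4 (5 mol %), NaHCO3 (1.05 equiv), DMF, 90 °C; aq KF, then acid–base extraction
Reagents that add atoms: tributyl(prenyl)stannane (8), CCCC[Sn](CCCC)(CCCC)CC=C(C)C
Why: Stille cross-coupling, where reductive elimination from the aryl–Pd–(η3-prenyl) intermediate at the less hindered terminus gives the linear prenyl arene; running the acid as its carboxylate salt prevents protodestannylation, and the remote stereocentre is unaffected.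

**Step 6**
Reactants: 9; 4, 2-prenylresorcinol (3 equiv, excess recovered)
Product: 10, 3-hydroxy-2-(3-methylbut-2-enyl)phenyl (R)-2-hydroxy-3-[4-hydroxy-3-(3-methylbut-2-enyl)phenyl]propanoate
Conditions: one pot: HMDS, cat. TMSCl, CH2Cl2, reflux, evaporate; (COCl)2, cat. DMF, CH2Cl2, 0 °C; add to 4, pyridine, CH2Cl2, −20 to 0 °C; then citric acid, MeOH–H2O, rt
Reagents that add atoms: none other than reactant 4 (CC(C)=CCc1c(O)cccc1O)
Why: Transient per-silylation then acyl chloride esterification, in which the TMS ester is converted to the acid chloride under neutral conditions, the excess symmetric diol is mono-acylated, and the TMS ethers are removed by mild acidic methanolysis; pyridine at low temperature avoids ketene formation, so the α-centre stays (R).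

**Step 7**
Reactants: 10
Product: 11, Glycybridin C, (R)-1-[2,4-dihydroxy-3-(3-methylbut-2-enyl)phenyl]-2-hydroxy-3-[4-hydroxy-3-(3-methylbut-2-enyl)phenyl]propan-1-one
Conditions: hν (254 nm, low-pressure Hg), degassed MeCN (5 mM), quartz/FEP flow coil, 20 °C, stopped at about 90% conversion
Reagents that add atoms: none
Why: Proposed new method: a regioconvergent, stereoretentive photo-Fries rearrangement of an unprotected, enantiopure α-hydroxyacyl aryl ester — excitation of the aryl ester homolyses the ArO–C(=O) bond to a solvent-caged phenoxyl/α-hydroxyacyl σ-radical pair that recombines at C6 (ortho) or C4 (para) faster than the acyl radical decarbonylates and without the α-carbon ever becoming planar, so (R) is retained; both sites tautomerise to the same 2,4-dihydroxy-3-prenylaryl ketone, which is shielded from further photochemistry by excited-state proton transfer in the o-hydroxy ketone, and MeCN hydrogen-bonds the phenols to suppress phenol–alkene photocyclisation; the closest known reaction is the photo-Fries rearrangement of aryl 3-arylpropanoates to 2'-hydroxydihydrochalcones.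

**Compound list**
1 | 1,3-bis(methoxymethoxy)benzene | COCOc1cccc(OCOC)c1 | starting material
2 | prenyl bromide | CC(C)=CCBr | starting material
3 | 1,3-bis(methoxymethoxy)-2-(3-methylbut-2-enyl)benzene | COCOc1cccc(OCOC)c1CC=C(C)C | intermediate
4 | 2-(3-methylbut-2-enyl)benzene-1,3-diol | CC(C)=CCc1c(O)cccc1O | intermediate
5 | D-tyrosine | N[C@H](Cc1ccc(O)cc1)C(=O)O | starting material
6 | 3-iodo-D-tyrosine | N[C@H](Cc1ccc(O)c(I)c1)C(=O)O | intermediate
7 | (R)-2-hydroxy-3-(4-hydroxy-3-iodophenyl)propanoic acid | O[C@H](Cc1ccc(O)c(I)c1)C(=O)O | intermediate
8 | tributyl(3-methylbut-2-enyl)stannane | CCCC[Sn](CCCC)(CCCC)CC=C(C)C | starting material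
9 | (R)-2-hydroxy-3-[4-hydroxy-3-(3-methylbut-2-enyl)phenyl]propanoic acid | CC(C)=CCc1cc(C[C@@H](O)C(=O)O)ccc1O | intermediate
10 | 3-hydroxy-2-(3-methylbut-2-enyl)phenyl (R)-2-hydroxy-3-[4-hydroxy-3-(3-methylbut-2-enyl)phenyl]propanoate | CC(C)=CCc1cc(C[C@@H](O)C(=O)Oc2cccc(O)c2CC=C(C)C)ccc1O | intermediate
11 | Glycybridin C | CC(C)=CCc1cc(C[C@@H](O)C(=O)c2ccc(O)c(CC=C(C)C)c2O)ccc1O | target

**Totals**
Total steps: 7. Longest linear sequence: 5 (steps 3–7, from D-tyrosine).

**Three steps most likely to fail**
1. Step 7 (proposed photo-Fries). Risks are cage escape to 4, decarbonylation, and phenol–prenyl photocyclisation. Fallback (known chemistry): protect 9 as the bis-TBS ether and convert it to the Weinreb amide; add 2,4-bis(methoxymethoxy)-3-prenylphenyllithium, made by Br/Li exchange on the corresponding aryl bromide; then remove TBS and MOM with HCl/MeOH. This is an ionic ketone synthesis in place of the photochemical acyl shift.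
2. Step 6 (one-pot transient silylation and esterification). Risks are premature loss of the TMS ether leading to oligo-esters, diacylation of 4, and partial racemisation. Fallback: isolate the bis-TBS ether of 9, couple it to 4 with EDC/DMAP (Steglich), carry the TBS groups through the photo-Fries step, and remove them with HF·pyridine at the end. This replaces transient protection and the acid chloride with stable protection and carbodiimide coupling, at a cost of two steps.
3. Step 5 (Stille prenylation). Risks are linear versus reverse-prenyl selectivity, protodestannylation, and tin removal from a polar acid. Fallback: avoid the iodide and Pd altogether. From the methyl ester of (R)-4-hydroxyphenyllactic acid, O-allylate, run a thermal aromatic Claisen rearrangement to the ortho-allyl phenol, convert allyl to prenyl by cross-metathesis with 2-methyl-2-butene (Grubbs II), and saponify to 9.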